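The earlier runs and the new flask were computed for substances that don't exist, and the scatter is random.

In the north run, the ratio of target gained to solid substrate lost between 10.0 s and 20.0 s was 0.505, but between 50.0 s and 120 s it was less, 0.231. Call this ratio, target gained per solid substrate lost, the capture share; it is a selectivity read over an interval, and it carries the scatter of the readings.

| flask | solid substrate | reagent | second substrate | remark | time |
|---|---|---|---|---|---|
| north-east | 0.088 M | 0.22 M | 0.176 M | run made earlier |  |
| north-west | 0.088 M | 0.11 M | 0.176 M | run made earlier |  |
| west | 0.088 M | 0.17 M | 0.176 M | run made earlier |  |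
| north | 0.18 M | 0.22 M | 0.176 M | run made earlier |  |
| maple | 0.088 M | 0.220 M | 0.176 M | everything together at the start | 3.0 min |
| alder | 0.088 M | 0.220 M (fed, over 80 s) | 0.176 M | all else is in the flask from the start; the feed brings no volume worth counting | 3.0 min |
| cedar | 0.088 M | 0.220 M | 0.176 M (fed, over 80 s) | all else is in the flask from the start; the feed brings no volume worth counting | 3.0 min |

north-east run (percent of the solid substrate charged)

| time / min | target / % | solid substrate / % |
|---|---|---|
| 0.417 | 19.2 | 50.6 |
| 1.00 | 41.1 | 1.0 |
| 2.00 | 48.1 | 0 |
| 3.00 | 48.2 | 0 |

north-west run (percent of the solid substrate charged)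

| time / s | target / % | solid substrate / % |
|---|---|---|
| 25.0 | 10.7 | 55.3 |
| 50.0 | 12.4 | 20.9 |
| 80.0 | 15.6 | 0 |
| 120 | 16.2 | 0.3 |

west run (percent of the solid substrate charged)

| time / s | target / % | solid substrate / % |
|---|---|---|
| 10.0 | 6.0 | 76.6 |
| 20.0 | 12.0 | 58.2 |
| 50.0 | 27.3 | 15.6 |
| 120 | 32.7 | 0 |

north run (percent of the solid substrate charged)

| time / s | target / % | solid substrate / % |
|---|---|---|
| 10.0 | 2.4 | 90.0 |
| 20.0 | 7.4 | 80.1 |
| 50.0 | 17.1 | 56.2 |
| 120 | 27.7 | 10.4 |

(each reading ± 1 percentage point)

- the flask that comes out highest in amount of target, in percent of the solid substrate charged, or "all alike" when all lie within 1.5 percentage points (maple / alder / cedar / all alike)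
- target at the end, in percent of the solid substrate charged, maple
- target at the end, in percent of the solid substrate charged, alder
- target at the end, in percent of the solid substrate charged, cedar

- given per volume of solution although it is solid: solid substrate
- at the start none of the solid substrate is in solution

By the last reading of the north run, target had taken 22.7% of the charged reagent. As my own estimate, I put the fall in the capture share down to second substrate taking reagent as well. Cedar, with second substrate fed slowly, should then hold its capture share while the solid dissolves, and alder, with reagent fed slowly, should lose it. My order is therefore cedar above maple above alder.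

The forecast gave 48.2% for maple, 22% for alder and 35% for cedar, with maple highest, and said: “Cedar is a guess, because second substrate was never varied”.

The simulation gives 49.5% for maple, 40.4% for alder and 74.5% for cedar, so cedar stands highest.

    solid substrate ⇌ starting material, rate k1*(cs1 - [starting material]) while solid is left; crystals form when [starting material] > cs1 (solubility = 49.0 mM, k = 0.0490 /s)
    starting material + reagent → target (k = 0.510 /M/s)
    second substrate + reagent → second product (k = 0.420 /M/s)
    2 starting material → self-condensation product (k = 0.790 /M/s)

At 1.33 min, with solid substrate at 0% in both flasks, the capture share over the whole feed is 0.718 in cedar and 0.335 in alder. In alder at 0.861 min, starting material goes to target at 0.62 times the rate at which it goes to self-condensation product, so target takes 38.3% of the starting material being used at that moment, and at 3.00 min that ratio stands at 6.5.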